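Numbering: ring A = C1, C2 (C=O), C3 (aroyl), C4 (enol carbon), C5, C9 (bridging C=O); ring B = C1, C8 (CMe2), C7 (CH), C6 (CH2), C5, C9; "endo" = on the face of ring B turned toward C2–C3–C4.
Enabling feature: ring A is a 2-aroyl-4,6-diprenylphloroglucinol held in a non-aromatic form, and its two prenyl-bearing carbons (C1, C5) are exactly the atoms joined by the three-carbon chain C8–C7–C6 of ring B.
Retrosynthetic cuts, in order: the geranyl C1'–C2' bond (sp3–sp2); C1–C8 together with C5–C6 (ring B); the two ring–prenyl bonds; the aryl–C(=O) bond to phloroglucinol.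
Forward: aroylphloroglucinol, double C-prenylation (future ring A), ring B by annulation with a 2-(acetoxymethyl) enal that brings C8, C7, C6 and a formyl group on C7, then C7–CHO to C7–CH2I, Negishi coupling with the nine-carbon (E)-dienyl iodide, deprotection.
Stereochemistry: C1 and C5 from a chiral ammonium–phenoxide ion pair in the first C–C bond formation (the tether forces the second bond onto the same face); C7 from exo-face protonation of an aldehyde enolate, stored at once as an internal aldol; the 2'E alkene from syn-carboalumination.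
Key step: step 7

Remarks on the chemistry (assumptions):
- The cinchona salt used is assumed to be the one of the two pseudoenantiomers that gives the sense of induction drawn.
- The neutral endo-formyl triketone enol 13 is expected to rest as its intramolecular C3 aldol, adamantane carbinol 14, so 14 is the isolated form. Base shifts this ring–chain equilibrium to the open side: in step 8 carbonate opens 14 to the potassium triketonate 15, which is methylated as it forms, so the neutral enol is not regenerated.
- O-Methylation in step 8 is drawn at the C4 oxygen; a C2-O-methyl regioisomer, if formed, converges on the same 25 in step 14 and may be carried along.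
- The phenol is carried as its 4-toluenesulfonate, chosen to survive AlCl3 and aqueous base.

Step 1
Reactants: 1 3-hydroxybenzoic acid
Product: 2 3-(4-methylphenylsulfonyloxy)benzoic acid
Conditions: TsCl (1.1 equiv), NaOH (aq.), THF/H2O, 0 °C to rt; then HCl to pH 2
Reagents that add atoms: 4-toluenesulfonyl chloride, Cc1ccc(cc1)S(=O)(=O)Cl
Why: Schotten–Baumann sulfonylation occurs at the phenoxide (any mixed sulfonic–carboxylic anhydride is hydrolysed again), and the aryl tosylate should survive AlCl3, cold aqueous KOH, CsOH at −50 °C and organozinc chemistry yet be cleaved by hot hydroxide in the last step.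

Step 2
Reactants: 2 3-(4-methylphenylsulfonyloxy)benzoic acid; 3 phloroglucinol
Product: 5 (2,4,6-trihydroxyphenyl)[3-(4-methylphenylsulfonyloxy)phenyl]methanone, via acid chloride 4 (not isolated)
Conditions: (COCl)2, DMF (cat.), CH2Cl2, rt, evaporation; then 3 (excess), AlCl3 (4 equiv), PhNO2, rt to 60 °C; aq. HCl
Reagents that add atoms: none
Why: Friedel–Crafts C-acylation of the threefold-symmetric, strongly activated triol can give only one monoketone, and the AlCl3-chelated product is deactivated against a second acylation.

Step 3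
Reactants: 5 (2,4,6-trihydroxyphenyl)[3-(4-methylphenylsulfonyloxy)phenyl]methanone; 6 prenyl bromide (1-bromo-3-methylbut-2-ene)
Product: 7 [2,4,6-trihydroxy-3,5-bis(3-methylbut-2-enyl)phenyl][3-(4-methylphenylsulfonyloxy)phenyl]methanone
Conditions: 6 (2.1 equiv), KOH (5% aq.), 0 °C; then aq. HCl
Reagents that add atoms: none
Why: In water the hydrogen-bonded acylphloroglucinol phenoxide is alkylated at carbon instead of oxygen (C-prenylation of acylphloroglucinols in aqueous base), the two free ring positions being the only nucleophilic carbons, while stoichiometry and low temperature hold back over-alkylated dienones.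

Step 4
Reactants: 8 diethyl 2-(propan-2-ylidene)malonate
Product: 9 2-(propan-2-ylidene)propane-1,3-diol
Conditions: iBu2AlH (4.5 equiv), CH2Cl2, −78 to 0 °C; aq. potassium sodium tartrate
Reagents that add atoms: none
Why: iBu2AlH reduces both conjugated esters in the 1,2-sense to the allylic diol, the fully substituted alkene being too hindered for conjugate hydride delivery.

Step 5
Reactants: 9 2-(propan-2-ylidene)propane-1,3-diol
Product: 10 2-(hydroxymethyl)-3-methylbut-2-enyl acetate
Conditions: Ac2O (1.0 equiv), Et3N, DMAP (cat.), CH2Cl2, 0 °C; diol and diacetate recycled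
Reagents that add atoms: acetic anhydride, CC(=O)OC(C)=O
Why: The two hydroxymethyl groups are homotopic, so DMAP-catalysed acylation with one equivalent of anhydride can give only one monoacetate, which is separated from recoverable diol and diacetate.

Step 6
Reactants: 10 2-(hydroxymethyl)-3-methylbut-2-enyl acetate
Product: 11 2-(acetoxymethyl)-3-methylbut-2-enal
Conditions: MnO2 (activated, excess), CH2Cl2, rt
Reagents that add atoms: none
Why: MnO2 oxidises the allylic primary alcohol selectively to the enal without over-oxidation and leaves the allylic acetate untouched.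

Step 7
Reactants: 7 [2,4,6-trihydroxy-3,5-bis(3-methylbut-2-enyl)phenyl][3-(4-methylphenylsulfonyloxy)phenyl]methanone; 11 2-(acetoxymethyl)-3-methylbut-2-enal
Product: 14 adamantane carbinol (internal C3–C10 aldol of the endo-formyl enol; hydroxyl on the C6 side), via 2-formylallyl dienone 12 (not isolated), via endo-formyl bicyclic enol 13 (not isolated)
Conditions: 11 (1.5 equiv), N-(9-anthracenylmethyl)cinchonidinium or N-(9-anthracenylmethyl)cinchoninium bromide (0.25 equiv; whichever gives the S dienone 12), CsOH·H2O (5 equiv), CH2Cl2, −50 °C; then AcOH, −50 °C to rt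
Reagents that add atoms: none
Why: The phenoxide of 7, held as an ion pair by the cinchona-derived cation, adds through one prenyl-bearing ring carbon to the β,β-dimethyl terminus of 11 (C1–C8), acetate is expelled by E1cB to give dienone 12, and the other prenyl-bearing carbon then adds to the new CH2 terminus (C5–C6) to give the aldehyde enolate of 13. The closest known reaction is the alkylative dearomatisation–annulation of 2-acyl-4,6-diprenylphloroglucinols with α-(acetoxymethyl) enals under cinchona phase-transfer catalysis, a double Michael addition with an E1cB step in between. Ring B closes by a 6-endo-trig conjugate addition; on neutralisation the nucleophilic C3 of 13 should add to the endo formyl group in a reversible 6-exo-trig aldol, so that the material is collected as 14, a ring–chain tautomer that base reopens in step 8. C1 is set by the chiral cation, which selects one of the two enantiotopic prenyl-bearing carbons together with its exposed face; C5 follows from C1 because the three-carbon tether can reach the second carbon only on the same face; C7 is set by protonation of the aldehyde enolate from the open exo face of ring B (formyl endo), and only this epimer can be stored as 14. The step needs C- over O-alkylation and annulation across C1/C5 instead of at C3, which the substrate secures through the aroyl group blocking C3, the mirror symmetry that makes the two reacting carbons equivalent, and the soft, hydrogen-bonded phenoxide. C3 and C10 of the cage are temporary stereocentres (C3 fixed by the cage, the hydroxyl expected away from the C8 methyl groups) and disappear in step 8.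

Step 8
Reactants: 14 adamantane carbinol
Product: 16 endo-7-formyl-4-methoxy-8,8-dimethyl-1,5-bis(3-methylbut-2-enyl)-3-[3-(4-methylphenylsulfonyloxy)benzoyl]bicyclo[3.3.1]non-3-ene-2,9-dione, via potassium triketonate 15 (not isolated)
Conditions: K2CO3 (3 equiv), Me2SO4 (2 equiv), acetone, 0 °C to rt
Reagents that add atoms: dimethyl sulfate, COS(=O)(=O)OC
Why: Carbonate deprotonates the cage carbinol and triggers a retro-aldol that breaks C3–C10 and releases the strongly stabilised potassium triketonate 15, which dimethyl sulfate O-methylates at the ring oxygen next to C5 (less hindered than the one next to the CMe2-flanked C1), so that the aldol can no longer re-form, while the mild heterogeneous base should not enolise the hindered aldehyde at C7.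

Step 9
Reactants: 16 endo-7-formyl methyl enol ether
Product: 17 endo-7-(hydroxymethyl)-4-methoxy-8,8-dimethyl-1,5-bis(3-methylbut-2-enyl)-3-[3-(4-methylphenylsulfonyloxy)benzoyl]bicyclo[3.3.1]non-3-ene-2,9-dione
Conditions: NaBH4 (1.0 equiv), MeOH/THF 1:4, −40 °C; aq. NH4Cl
Reagents that add atoms: none
Why: Chemoselective borohydride reduction: at low temperature the aldehyde reacts much faster than the vinylogous ester carbonyls or the C9 ketone flanked by two quaternary carbons, and C7 is not touched.

Step 10
Reactants: 17 endo-7-(hydroxymethyl) compound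
Product: 18 endo-7-(iodomethyl)-4-methoxy-8,8-dimethyl-1,5-bis(3-methylbut-2-enyl)-3-[3-(4-methylphenylsulfonyloxy)benzoyl]bicyclo[3.3.1]non-3-ene-2,9-dione
Conditions: PPh3, imidazole, I2, toluene/MeCN 3:1, rt to 50 °C, dark
Reagents that add atoms: iodine, [I][I]
Why: Appel-type iodination converts the primary alcohol through its alkoxyphosphonium salt by SN2 displacement at the CH2 carbon, so C7 is not involved, and the trisubstituted alkenes are spared because the iodine is consumed by the phosphine.

Step 11
Reactants: 19 5-bromo-2-methylpent-2-ene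
Product: 20 6-methylhept-5-en-1-yne
Conditions: LiC≡CH·H2NCH2CH2NH2 (1.3 equiv), DMSO, 10 °C to rt
Reagents that add atoms: lithium acetylide–ethylenediamine complex, [Li+].[C-]#C.NCCN
Why: SN2 alkylation of lithium acetylide by an unhindered primary homoallylic bromide in DMSO.

Step 12
Reactants: 20 6-methylhept-5-en-1-yne
Product: 22 (E)-1-iodo-2,6-dimethylhepta-1,5-diene, via alkenyldimethylalane 21 (not isolated)
Conditions: Me3Al (2 equiv), Cp2ZrCl2 (0.2 equiv), CH2Cl2, 0 °C to rt; then I2, THF, −30 to 0 °C
Reagents that add atoms: trimethylaluminium, C[Al](C)C; iodine, [I][I]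
Why: The Negishi Cp2ZrCl2-catalysed carboalumination adds methyl and aluminium syn across the terminal alkyne with aluminium at the terminus, and iododealumination with retention gives the E iodide, the remote trisubstituted alkene being inert to carbometalation.

Step 13
Reactants: 18 endo-7-(iodomethyl) compound; 22 (E)-1-iodo-2,6-dimethylhepta-1,5-diene
Product: 24 endo-7-[(2E)-3,7-dimethylocta-2,6-dienyl]-4-methoxy-8,8-dimethyl-1,5-bis(3-methylbut-2-enyl)-3-[3-(4-methylphenylsulfonyloxy)benzoyl]bicyclo[3.3.1]non-3-ene-2,9-dione, via alkylzinc iodide 23 (not isolated)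
Conditions: Zn dust (activated by BrCH2CH2Br and Me3SiCl), LiCl, THF, 40 °C; then 22 (1.3 equiv), Pd(PPh3)4 (5 mol%), THF, rt to 50 °C
Reagents that add atoms: none
Why: Zinc inserts into the primary C–I bond without touching ketones, the vinylogous ester or the aryl sulfonate, and the Negishi sp3–sp2 coupling under zerovalent palladium joins the alkylzinc to the alkenyl iodide with retention of the E geometry, reductive elimination being faster than β-hydride elimination.

Step 14
Reactants: 24 O-methyl O-tosyl protected target
Product: 25 (1S,5S,7S)-7-[(2E)-3,7-dimethylocta-2,6-dienyl]-4-hydroxy-3-(3-hydroxybenzoyl)-8,8-dimethyl-1,5-bis(3-methylbut-2-enyl)bicyclo[3.3.1]non-3-ene-2,9-dione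
Conditions: LiOH·H2O (10 equiv), 1,4-dioxane/H2O 4:1, 90 °C; then 1 M HCl, 0 °C, to pH 3
Reagents that add atoms: lithium hydroxide, [Li+].[OH-]
Why: Hydroxide adds to C4 of the vinylogous methyl ester and expels methoxide (addition–elimination) and attacks sulfur of the aryl sulfonate to free the phenoxide, the resulting triketonate–phenoxide dianion being inert to further hydroxide and no stereocentre being epimerisable (C1 and C5 quaternary, C7 not α to a carbonyl group).

Compound list
1 | 3-hydroxybenzoic acid | O=C(O)c1cccc(O)c1 | starting material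
2 | 3-(4-methylphenylsulfonyloxy)benzoic acid | Cc1ccc(cc1)S(=O)(=O)Oc1cccc(c1)C(=O)O | intermediate
3 | phloroglucinol (benzene-1,3,5-triol) | Oc1cc(O)cc(O)c1 | starting material
4 | 3-(4-methylphenylsulfonyloxy)benzoyl chloride | Cc1ccc(cc1)S(=O)(=O)Oc1cccc(c1)C(=O)Cl | intermediate
5 | (2,4,6-trihydroxyphenyl)[3-(4-methylphenylsulfonyloxy)phenyl]methanone | Cc1ccc(cc1)S(=O)(=O)Oc1cccc(c1)C(=O)c1c(O)cc(O)cc1O | intermediate
6 | prenyl bromide (1-bromo-3-methylbut-2-ene) | CC(C)=CCBr | starting material
7 | [2,4,6-trihydroxy-3,5-bis(3-methylbut-2-enyl)phenyl][3-(4-methylphenylsulfonyloxy)phenyl]methanone | CC(C)=CCc1c(O)c(CC=C(C)C)c(O)c(C(=O)c2cccc(OS(=O)(=O)c3ccc(C)cc3)c2)c1O | intermediate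
8 | diethyl 2-(propan-2-ylidene)malonate | CCOC(=O)C(=C(C)C)C(=O)OCC | starting material
9 | 2-(propan-2-ylidene)propane-1,3-diol | CC(C)=C(CO)CO | intermediate
10 | 2-(hydroxymethyl)-3-methylbut-2-enyl acetate | CC(C)=C(CO)COC(C)=O | intermediate
11 | 2-(acetoxymethyl)-3-methylbut-2-enal | CC(C)=C(C=O)COC(C)=O | intermediate
12 | 2-formylallyl dienone: dearomatised 7 carrying a CMe2–C(=CH2)–CHO group on one prenyl-bearing ring carbon (future C1, configured as in 25) | C=C(C=O)C(C)(C)[C@]1(CC=C(C)C)C(=O)C(C(=O)c2cccc(OS(=O)(=O)c3ccc(C)cc3)c2)=C(O)C(CC=C(C)C)=C1O | intermediate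
13 | endo-formyl bicyclic enol: endo-7-formyl-4-hydroxy-8,8-dimethyl-1,5-bis(3-methylbut-2-enyl)-3-[3-(4-methylphenylsulfonyloxy)benzoyl]bicyclo[3.3.1]non-3-ene-2,9-dione (C1, C5, C7 arranged in space as in 25) | O=C[C@H]1C[C@]2(CC=C(C)C)C(=O)[C@@](CC=C(C)C)(C(=O)C(C(=O)c3cccc(OS(=O)(=O)c4ccc(C)cc4)c3)=C2O)C1(C)C | intermediate
14 | adamantane carbinol: 10-hydroxy-8,8-dimethyl-1,5-bis(3-methylbut-2-enyl)-3-[3-(4-methylphenylsulfonyloxy)benzoyl]tricyclo[3.3.1.1(3,7)]decane-2,4,9-trione (bicycle numbering kept; C10 = former formyl carbon bonded to C3 and C7; hydroxyl on the C6 side) | O[C@H]3[C@H]1C[C@]2(CC=C(C)C)C(=O)[C@@](CC=C(C)C)(C(=O)[C@@]3(C(=O)c4cccc(OS(=O)(=O)c5ccc(C)cc5)c4)C2=O)C1(C)C | intermediate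
15 | potassium triketonate: potassium salt of the ring-opened endo-7-formyl triketone (C3–C10 bond of 14 broken; charge drawn on the C4 oxygen) | [K+].O=C[C@H]1C[C@]2(CC=C(C)C)C(=O)[C@@](CC=C(C)C)(C(=O)C(C(=O)c3cccc(OS(=O)(=O)c4ccc(C)cc4)c3)=C2[O-])C1(C)C | intermediate
16 | endo-7-formyl-4-methoxy-8,8-dimethyl-1,5-bis(3-methylbut-2-enyl)-3-[3-(4-methylphenylsulfonyloxy)benzoyl]bicyclo[3.3.1]non-3-ene-2,9-dione | O=C[C@H]1C[C@]2(CC=C(C)C)C(=O)[C@@](CC=C(C)C)(C(=O)C(C(=O)c3cccc(OS(=O)(=O)c4ccc(C)cc4)c3)=C2OC)C1(C)C | intermediate
17 | endo-7-(hydroxymethyl)-4-methoxy-8,8-dimethyl-1,5-bis(3-methylbut-2-enyl)-3-[3-(4-methylphenylsulfonyloxy)benzoyl]bicyclo[3.3.1]non-3-ene-2,9-dione | OC[C@H]1C[C@]2(CC=C(C)C)C(=O)[C@@](CC=C(C)C)(C(=O)C(C(=O)c3cccc(OS(=O)(=O)c4ccc(C)cc4)c3)=C2OC)C1(C)C | intermediate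
18 | endo-7-(iodomethyl)-4-methoxy-8,8-dimethyl-1,5-bis(3-methylbut-2-enyl)-3-[3-(4-methylphenylsulfonyloxy)benzoyl]bicyclo[3.3.1]non-3-ene-2,9-dione | IC[C@H]1C[C@]2(CC=C(C)C)C(=O)[C@@](CC=C(C)C)(C(=O)C(C(=O)c3cccc(OS(=O)(=O)c4ccc(C)cc4)c3)=C2OC)C1(C)C | intermediate
19 | 5-bromo-2-methylpent-2-ene | CC(C)=CCCBr | starting material
20 | 6-methylhept-5-en-1-yne | CC(C)=CCCC#C | intermediate
21 | (E)-(2,6-dimethylhepta-1,5-dienyl)dimethylalane | CC(C)=CCC/C(C)=C/[Al](C)C | intermediate
22 | (E)-1-iodo-2,6-dimethylhepta-1,5-diene | CC(C)=CCC/C(C)=C/I | intermediate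
23 | alkylzinc iodide: the C7–CH2–ZnI compound derived from 18 (endo) | I[Zn]C[C@H]1C[C@]2(CC=C(C)C)C(=O)[C@@](CC=C(C)C)(C(=O)C(C(=O)c3cccc(OS(=O)(=O)c4ccc(C)cc4)c3)=C2OC)C1(C)C | intermediate
24 | endo-7-[(2E)-3,7-dimethylocta-2,6-dienyl]-4-methoxy-8,8-dimethyl-1,5-bis(3-methylbut-2-enyl)-3-[3-(4-methylphenylsulfonyloxy)benzoyl]bicyclo[3.3.1]non-3-ene-2,9-dione | CC(C)=CCC/C(C)=C/C[C@H]1C[C@]2(CC=C(C)C)C(=O)[C@@](CC=C(C)C)(C(=O)C(C(=O)c3cccc(OS(=O)(=O)c4ccc(C)cc4)c3)=C2OC)C1(C)C | intermediate
25 | (1S,5S,7S)-7-[(2E)-3,7-dimethylocta-2,6-dienyl]-4-hydroxy-3-(3-hydroxybenzoyl)-8,8-dimethyl-1,5-bis(3-methylbut-2-enyl)bicyclo[3.3.1]non-3-ene-2,9-dione (geranyl endo) | CC(C)=CCC/C(C)=C/C[C@H]1C[C@]2(CC=C(C)C)C(=O)[C@@](CC=C(C)C)(C(=O)C(C(=O)c3cccc(O)c3)=C2O)C1(C)C | target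

Total step count: 14. Longest linear sequence: 9 steps (steps 1, 2, 3, 7, 8, 9, 10, 13, 14).

Steps most likely to fail

Step 7. The ion pair may discriminate poorly between the two enantiotopic carbon–face pairs of the phenoxide, giving low enantiomeric purity, and the aldehyde enolate may equilibrate before it is protonated, which erodes the endo selectivity that the aldol capture relies on. Fallback: starting again from 7 and 11, the annulation is run without chiral control under kinetic conditions (LiN(SiMe3)2, THF, 0 °C, cold AcOH quench). This should give 14 together with its mirror image, the ent-adamantane carbinol F1. The two are separated by preparative chromatography on an amylose tris(3,5-dimethylphenylcarbamate) stationary phase, and the route is rejoined at 14.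

Step 13. Zinc insertion into the β-branched primary iodide may be slow, the transient primary radical may cyclise onto a neighbouring prenyl double bond, and the alkylzinc may be protonated before it couples. Fallback: the polarity of the coupling is reversed. Setting out from 22, iodine–lithium exchange (t-BuLi, Et2O, −78 °C) gives (E)-(2,6-dimethylhepta-1,5-dienyl)lithium F2, and ZnCl2 converts it into (E)-(2,6-dimethylhepta-1,5-dienyl)zinc chloride F3. Iodide 18 then serves as the electrophile in an alkyl–alkenyl Negishi coupling of an unactivated primary iodide (Pd2(dba)3, P(c-C5H9)3, N-methylimidazole, THF/NMP, 80 °C), which returns to the route at 24.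

Step 8. The liberated endo aldehyde may epimerise at C7 during the basic methylation, or may condense with acetone, before the enolate is fully O-methylated. Fallback: the order of events is changed so that the aldehyde is consumed as it is released. Setting out from 14, NaOMe (1.1 equiv) in MeOH/THF at −40 °C opens the cage in the presence of NaBH4, and acidification with 1 M HCl to pH 4 should give the endo-7-(hydroxymethyl) triketone enol F4. Its acidic enol alone is then O-methylated with Me3SiCHN2 (MeOH/toluene, 0 °C), and the route is rejoined at 17.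

Further compounds
F1 | step 7 | ent-adamantane carbinol (mirror image of 14) | O[C@@H]3[C@@H]1C[C@@]2(CC=C(C)C)C(=O)[C@](CC=C(C)C)(C(=O)[C@]3(C(=O)c4cccc(OS(=O)(=O)c5ccc(C)cc5)c4)C2=O)C1(C)C
F2 | step 13 | (E)-(2,6-dimethylhepta-1,5-dienyl)lithium | CC(C)=CCC/C(C)=C/[Li]
F3 | step 13 | (E)-(2,6-dimethylhepta-1,5-dienyl)zinc chloride | CC(C)=CCC/C(C)=C/[Zn]Cl
F4 | step 8 | endo-7-(hydroxymethyl)-4-hydroxy-8,8-dimethyl-1,5-bis(3-methylbut-2-enyl)-3-[3-(4-methylphenylsulfonyloxy)benzoyl]bicyclo[3.3.1]non-3-ene-2,9-dione | OC[C@H]1C[C@]2(CC=C(C)C)C(=O)[C@@](CC=C(C)C)(C(=O)C(C(=O)c3cccc(OS(=O)(=O)c4ccc(C)cc4)c3)=C2O)C1(C)C
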